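At early times the earlier runs show Z and not chains: the epsilon run has Z at 0% after 4.00 min, 12% after 12.0 min and 28% after 25.0 min.

| flask | Q | E | remark | time |
|---|---|---|---|---|
| epsilon | 2.5 M | 8.2 mM | run made earlier |  |
| alpha | 2.4 M | 8.2 mM | run made earlier |  |
| Saturday's | 2.0 M | 8.2 mM |  | 50 min |
| Sunday's | 3.0 M | 8.2 mM |  | 50 min |

| run | time / min | Z / % | Q / % |
|---|---|---|---|
| epsilon | 2.00 | 0 | 100 |
| epsilon | 4.00 | 0 | 101 |
| epsilon | 8.00 | 4 | 94 |
| epsilon | 12.0 | 12 | 91 |
| epsilon | 25.0 | 28 | 77 |
| alpha | 2.00 | 2 | 98 |
| alpha | 6.00 | 5 | 93 |
| alpha | 12.0 | 9 | 94 |
| alpha | 20.0 | 20 | 80 |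
| alpha | 25.0 | 27 | 74 |

(scatter of a reading: 2 percentage points)

- which of the two ends with the longer chains by the average number of monomer units in a chain (chains begun, living or dead) ("neither" if they lie within 10%) (Saturday's / Sunday's / neither)
- average number of monomer units in a chain (chains begun, living or dead) at the end, Saturday's
- average number of monomer units in a chain (chains begun, living or dead) at the end, Sunday's

- the average divides the monomer in chains by the number of chains begun, living and dead together
- the earlier runs do not show the number of chains; that part of a forecast is a guess

Two chemists argue over the end of these flasks, and they share one reckoning. Saturday's has n = 244 and Sunday's n = 366, where n is the charge ratio, [Q] charged over [E] charged. If x is the fraction of Q reacted and standing in chains and f the fraction of charged E that has begun a chain (the initiator efficiency, read at one moment), the average length is x·n/f.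

The first chemist works from the late end. With f near one and about 50% reacted, the length is close to x·n. The forecast takes this side, “The initiator should be essentially consumed”, and prints Sunday's, with 120 for Saturday's and 180 for Sunday's.

The second chemist works from the early end. The slow start suggests chains still being begun, so this chemist guesses that half of E has begun one by the end. With the same x, the length is then n itself, 244 and 366.

Neither can be tested on the readings, which hold no chain count.

The flask gives 125 for Saturday's and 198 for Sunday's, so Sunday's ends longer.

2 E → X (k = 0.850 M⁻¹ min⁻¹); E + Z → E.Z (k = 0.0510 M⁻¹ min⁻¹); Z + J → Q + J, rate k3*[J] as long as [Z] is above zero (k = 0.330 min⁻¹); Q + J → Z + J, rate k4*[J]*[Q] (k = 2.20 M⁻¹ min⁻¹); Q + E → J + Z (k = 0.0550 M⁻¹ min⁻¹) Saturday's at 50.0 min held J, the living end, at 0.00725 M, which makes f 0.884, and x·n/f with 45.4% reacted returns 125. The second chemist's f, far below one, belongs to early Saturday's: at 5.00 min, 2.03% reacted and a length of 12.1 put f at 0.409.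

Saturday's flask read at 80 min has 36.7% of its Q left, and x·n/f with the same f gives 175. The computed length there is 174.

The data come from a simulation for substances that don't exist; the scatter is artificial.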